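**Plan**

Ring numbering used throughout: C1 (carbinol carbon carrying the vanillate), C2 (isopropyl), C3=C4, C5 (tertiary carbinol), C6, C7, C8=C9 (methyl on C9), C10 (CH2).
Retrosynthesis: cut the ester C–O bond, then the ring bond C9–C10, then the C3=C4 double bond; this leaves a linalool-derived α-silyloxy aldehyde (C4–C9 with both methyls) and an aldol-derived sulfone (C1–C3, C10, isopropyl).
Enabling feature: in the ten-membered ring the C1 carbinol lies two atoms from the E-trisubstituted C8=C9 alkene, with the methyl on the near carbon C9 (homoallylic alcohol C1(O)–C10H2–C9(Me)=C8H). Syn addition of an epoxide CH2 and hydrogen across a 2-alkyne gives exactly this unit, so one reductive alkyne–epoxide coupling can close the ring, fix the alkene geometry and unveil the C1–OH.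
Forward: the two fragments are made in parallel and joined by Julia–Kocienski olefination; the chlorohydrin is closed to the epoxide; the ring is closed by nickel-catalysed reductive cyclization of the epoxy-alkyne; esterification and desilylation follow.
Stereochemistry: C5 from (R)-linalool; C1 and C2 from an auxiliary-controlled syn-aldol with chloroacetaldehyde; E-C3=C4 from the Julia–Kocienski step; E-C8=C9 from the syn addition in the key step.

Key step: step 14

Assumption: anhydrous chloroacetaldehyde is freshly distilled from the commercial aqueous solution, and (R)-linalool of high enantiomeric purity is used, since its purity sets that of C5.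

**Route**

Step 1
Reactants: 1 (R)-4-benzyloxazolidin-2-one; 2 3-methylbutanoyl chloride
Product: 3 (R)-4-benzyl-3-(3-methylbutanoyl)oxazolidin-2-one
Conditions: Et3N, DMAP (cat.), CH2Cl2, 0 °C → rt
Reagents that add atoms: none
Why: DMAP-catalysed N-acylation of the oxazolidinone by the acid chloride should give the imide without touching the stereocentre.

Step 2
Reactants: 3 (R)-4-benzyl-3-(3-methylbutanoyl)oxazolidin-2-one; 4 chloroacetaldehyde (anhydrous)
Product: 7 (R)-4-benzyl-3-[(2R,3R)-4-chloro-3-hydroxy-2-(propan-2-yl)butanoyl]oxazolidin-2-one, via Z-boron enolate 5 (not isolated), via boron aldolate 6 (not isolated)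
Conditions: Bu2BOTf, i-Pr2NEt, CH2Cl2, −78 → 0 °C; then 4, −78 → 0 °C; pH 7 buffer, MeOH, H2O2, 0 °C
Reagents that add atoms: none
Why: Evans syn-aldol reaction, in which the Z-boron enolate adds through a chair Zimmerman–Traxler transition state on the face away from the benzyl group, should set the isopropyl-bearing carbon and the carbinol carbon together (syn, 2R,3R) while the chlorine stays as a latent epoxide.

Step 3
Reactants: 7 (R)-4-benzyl-3-[(2R,3R)-4-chloro-3-hydroxy-2-(propan-2-yl)butanoyl]oxazolidin-2-one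
Product: 8 (R)-4-benzyl-3-[(2R,3R)-4-chloro-2-(propan-2-yl)-3-(triethylsilyloxy)butanoyl]oxazolidin-2-one
Conditions: TESOTf, 2,6-lutidine, CH2Cl2, −78 → 0 °C
Reagents that add atoms: triethylsilyl trifluoromethanesulfonate, CC[Si](CC)(CC)OS(=O)(=O)C(F)(F)F
Why: silylation of the secondary alcohol with the silyl triflate and a hindered base should block retro-aldol cleavage and premature epoxide closure in the later basic and reductive steps.

Step 4
Reactants: 8 (R)-4-benzyl-3-[(2R,3R)-4-chloro-2-(propan-2-yl)-3-(triethylsilyloxy)butanoyl]oxazolidin-2-one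
Product: 9 (2S,3R)-4-chloro-2-(propan-2-yl)-3-(triethylsilyloxy)butan-1-ol
Conditions: LiBH4, MeOH (1 equiv), THF, 0 °C
Reagents that add atoms: none
Why: reductive cleavage of the N-acyl oxazolidinone by hydride attack at the exocyclic carbonyl should release the primary alcohol and the recoverable auxiliary without touching the primary chloride or the silyl ether.

Step 5
Reactants: 9 (2S,3R)-4-chloro-2-(propan-2-yl)-3-(triethylsilyloxy)butan-1-ol
Product: 10 5-{[(2R,3R)-4-chloro-2-(propan-2-yl)-3-(triethylsilyloxy)butyl]sulfanyl}-1-phenyl-1H-tetrazole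
Conditions: 1-phenyl-1H-tetrazole-5-thiol, PPh3, DIAD, THF, 0 °C → rt
Reagents that add atoms: 1-phenyl-1H-tetrazole-5-thiol, Sc1nnnn1-c1ccccc1
Why: Mitsunobu thioetherification, in which the acidic thiol displaces the activated primary alcohol by SN2 at a CH2 group, should proceed with no stereocentre involved.

Step 6
Reactants: 10 5-{[(2R,3R)-4-chloro-2-(propan-2-yl)-3-(triethylsilyloxy)butyl]sulfanyl}-1-phenyl-1H-tetrazole
Product: 11 5-{[(2R,3R)-4-chloro-2-(propan-2-yl)-3-(triethylsilyloxy)butyl]sulfonyl}-1-phenyl-1H-tetrazole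
Conditions: mCPBA, CH2Cl2, 0 °C → rt
Reagents that add atoms: 3-chloroperoxybenzoic acid (mCPBA), OOC(=O)c1cccc(Cl)c1
Why: peracid oxidation of the sulfide through the sulfoxide should give the sulfone cleanly because the molecule has no alkene at this stage.

Step 7
Reactants: 12 (R)-linalool
Product: 13 tert-butyl{[(3R)-3,7-dimethylocta-1,6-dien-3-yl]oxy}dimethylsilane
Conditions: TBSOTf, 2,6-lutidine, CH2Cl2, 0 °C → rt
Reagents that add atoms: tert-butyldimethylsilyl trifluoromethanesulfonate, CC(C)(C)[Si](C)(C)OS(=O)(=O)C(F)(F)F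
Why: silylation of the tertiary allylic alcohol with the reactive silyl triflate should protect it while leaving the linalool stereocentre (the future C5) untouched.

Step 8
Reactants: 13 tert-butyl{[(3R)-3,7-dimethylocta-1,6-dien-3-yl]oxy}dimethylsilane
Product: 15 (4R)-4-(tert-butyldimethylsilyloxy)-4-methylhex-5-enal, via ozonide 14 (not isolated)
Conditions: O3, CH2Cl2, −78 °C (Sudan Red 7B end-point); then PPh3, −78 °C → rt
Reagents that add atoms: ozone, [O-][O+]=O
Why: chemoselective ozonolysis should cleave the electron-rich trisubstituted alkene far faster than the vinyl group next to the silyloxy-bearing quaternary carbon, and phosphine reduction of the ozonide gives the aldehyde.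

Step 9
Reactants: 15 (4R)-4-(tert-butyldimethylsilyloxy)-4-methylhex-5-enal
Product: 16 tert-butyl{[(3R)-7,7-dibromo-3-methylhepta-1,6-dien-3-yl]oxy}dimethylsilane
Conditions: CBr4, PPh3, CH2Cl2, 0 °C
Reagents that add atoms: carbon tetrabromide, BrC(Br)(Br)Br
Why: first stage of the Corey–Fuchs alkyne synthesis, a Wittig reaction of the ylide Ph3P=CBr2 formed in the flask with the unhindered aldehyde.

Step 10
Reactants: 16 tert-butyl{[(3R)-7,7-dibromo-3-methylhepta-1,6-dien-3-yl]oxy}dimethylsilane
Product: 18 tert-butyldimethyl{[(3R)-3-methyloct-1-en-6-yn-3-yl]oxy}silane, via lithium acetylide 17 (not isolated)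
Conditions: n-BuLi (2.2 equiv), THF, −78 °C; then MeI, −78 °C → rt
Reagents that add atoms: iodomethane, CI
Why: second stage of the Corey–Fuchs sequence, in which Br/Li exchange, α-elimination and Fritsch–Buttenberg–Wiechell shift give the lithium acetylide that is C-methylated in the same flask.

Step 11
Reactants: 18 tert-butyldimethyl{[(3R)-3-methyloct-1-en-6-yn-3-yl]oxy}silane
Product: 20 (2R)-2-(tert-butyldimethylsilyloxy)-2-methylhept-5-ynal, via diol 19 (not isolated)
Conditions: OsO4 (cat.), NaIO4, 2,6-lutidine, 1,4-dioxane/H2O, rt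
Reagents that add atoms: osmium tetroxide, O=[Os](=O)(=O)=O; sodium periodate, [Na+].[O-]I(=O)(=O)=O
Why: Lemieux–Johnson cleavage, in which OsO4 dihydroxylates the alkene much faster than the internal alkyne and periodate cleaves the diol, should give the non-enolizable α-silyloxy aldehyde.

Step 12
Reactants: 11 5-{[(2R,3R)-4-chloro-2-(propan-2-yl)-3-(triethylsilyloxy)butyl]sulfonyl}-1-phenyl-1H-tetrazole; 20 (2R)-2-(tert-butyldimethylsilyloxy)-2-methylhept-5-ynal
Product: 22 {[(2R,3S,4E,6R)-1-chloro-6-methyl-3-(propan-2-yl)-2-(triethylsilyloxy)undec-4-en-9-yn-6-yl]oxy}(tert-butyl)dimethylsilane, via potassium sulfonyl carbanion 21 (not isolated)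
Conditions: KN(SiMe3)2, DME, −78 °C; then 20, −78 °C → rt
Reagents that add atoms: none
Why: Julia–Kocienski olefination (addition of the metalated tetrazolyl sulfone, Smiles rearrangement, anti-elimination of SO2 and tetrazolate) should give the E-alkene, favoured by the potassium counter-ion in DME and the α-branched aldehyde.

Step 13
Reactants: 22 {[(2R,3S,4E,6R)-1-chloro-6-methyl-3-(propan-2-yl)-2-(triethylsilyloxy)undec-4-en-9-yn-6-yl]oxy}(tert-butyl)dimethylsilane
Product: 24 (2R)-2-[(3S,4E,6R)-6-(tert-butyldimethylsilyloxy)-2,6-dimethylundec-4-en-9-yn-3-yl]oxirane, via chlorohydrin alkoxide 23 (not isolated)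
Conditions: TBAF, THF, 0 °C → rt
Reagents that add atoms: none
Why: fluoride should cleave the secondary triethylsilyl ether selectively over the hindered tertiary tert-butyldimethylsilyl ether, and the freed alkoxide displaces the vicinal chloride in a 3-exo-tet Williamson closure with retention at the carbinol carbon.

Step 14
Reactants: 24 (2R)-2-[(3S,4E,6R)-6-(tert-butyldimethylsilyloxy)-2,6-dimethylundec-4-en-9-yn-3-yl]oxirane
Product: 26 (1S,2S,3E,5R,8E)-5-(tert-butyldimethylsilyloxy)-5,9-dimethyl-2-(propan-2-yl)cyclodeca-3,8-dien-1-ol, via diethylborinate 25 (not isolated)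
Conditions: Ni(cod)2 (20 mol %), PBu3 (40 mol %), Et3B (4 equiv), THF/toluene, 25 → 60 °C, syringe-pump addition of 24 (final 0.005 M); aq. NaHCO3 work-up
Reagents that add atoms: none
Why: Proposed new method: zerovalent nickel carrying PBu3 is expected to add oxidatively to the epoxide at its CH2 carbon (SN2-type, assisted by Et3B on oxygen) and to insert the tethered alkyne syn into the new Ni–C bond, giving an alkenyl(alkoxy)nickel metallacycle; ethyl transfer from Et3B to nickel, β-hydride elimination of ethene and C–H reductive elimination then place the alkenyl hydrogen cis to the new C–C bond and release the product as borinate 25. The closest known reaction type is the nickel-catalysed reductive coupling of alkynes with terminal epoxides, established intermolecularly and for endo-selective closure of five- and six-membered rings, together with nickel-catalysed reductive alkyne–aldehyde macrocyclization; what is new is its use to close a ten-membered carbocycle. The ring closes in a ten-membered endo mode (endo at the epoxide, endo-dig at the alkyne, so both epoxide carbons and both alkyne carbons end up in the ring), forming the bond between the epoxide CH2 (C10) and the methyl-bearing alkyne carbon (C9). No stereocentre is created: C1 keeps the configuration of the epoxide because its C–O bond is never broken, C2 and C5 are spectators, and the E geometry of C8=C9 follows from the syn addition of carbon and hydrogen across the alkyne. The step needs attack at the unsubstituted epoxide carbon (secured by sterics), C–C bond formation at the methyl-bearing alkyne carbon (the usual sense for methyl-substituted alkynes with a small phosphine, and the one that gives the E-cyclodecene instead of a nine-membered ring with an exocyclic ethylidene), and cyclization ahead of oligomerization (secured by slow addition at high dilution). The tertiary allylic alcohol is kept silylated so that zerovalent nickel and Et3B cannot ionize it, and the isolated E-alkene lacks the activation needed for a competing enyne cyclization.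

Step 15
Reactants: 27 vanillic acid
Product: 29 4-(tert-butyldimethylsilyloxy)-3-methoxybenzoic acid, via bis-silyl ester 28 (not isolated)
Conditions: TBSCl, imidazole, DMF, rt; then AcOH/THF/H2O, rt
Reagents that add atoms: tert-butyldimethylsilyl chloride, CC(C)(C)[Si](C)(C)Cl
Why: silylation of both acidic OH groups followed by selective hydrolysis of the labile silyl ester should leave the phenol protected and the acid free.

Step 16
Reactants: 26 (1S,2S,3E,5R,8E)-5-(tert-butyldimethylsilyloxy)-5,9-dimethyl-2-(propan-2-yl)cyclodeca-3,8-dien-1-ol; 29 4-(tert-butyldimethylsilyloxy)-3-methoxybenzoic acid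
Product: 31 (1S,2S,3E,5R,8E)-5-(tert-butyldimethylsilyloxy)-5,9-dimethyl-2-(propan-2-yl)cyclodeca-3,8-dien-1-yl 4-(tert-butyldimethylsilyloxy)-3-methoxybenzoate, via mixed anhydride 30 (not isolated)
Conditions: 2,4,6-trichlorobenzoyl chloride, Et3N, THF, rt; then 26, DMAP, toluene, rt → 40 °C
Reagents that add atoms: none
Why: Yamaguchi esterification, in which DMAP attacks the less hindered vanilloyl carbonyl of the mixed anhydride and the acylpyridinium acylates the hindered secondary alcohol, should give the ester with retention at C1.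

Step 17
Reactants: 31 (1S,2S,3E,5R,8E)-5-(tert-butyldimethylsilyloxy)-5,9-dimethyl-2-(propan-2-yl)cyclodeca-3,8-dien-1-yl 4-(tert-butyldimethylsilyloxy)-3-methoxybenzoate
Product: 32 (1S,2S,3E,5R,8E)-5-hydroxy-5,9-dimethyl-2-(propan-2-yl)cyclodeca-3,8-dien-1-yl 4-hydroxy-3-methoxybenzoate (CNP0162316.1)
Conditions: TBAF, THF, 0 → 45 °C
Reagents that add atoms: none
Why: fluoride-mediated desilylation should remove the aryl silyl ether at once and the tertiary allylic silyl ether on warming, under non-acidic conditions that avoid transannular cyclization of the ring diene and leave the aryl ester intact.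

**Compound list**

1 | (R)-4-benzyloxazolidin-2-one | O=C1N[C@H](Cc2ccccc2)CO1 | starting material
2 | 3-methylbutanoyl chloride | CC(C)CC(Cl)=O | starting material
3 | (R)-4-benzyl-3-(3-methylbutanoyl)oxazolidin-2-one | CC(C)CC(=O)N1[C@H](Cc2ccccc2)COC1=O | intermediate
4 | chloroacetaldehyde | ClCC=O | starting material
5 | Z-dibutylboron enolate of 3 | CC(C)/C=C(\OB(CCCC)CCCC)N1[C@H](Cc2ccccc2)COC1=O | intermediate (not isolated)
6 | dibutylboron aldolate of 7 | O=C1OC[C@@H](Cc2ccccc2)N1C(=O)[C@@H]([C@@H](OB(CCCC)CCCC)CCl)C(C)C | intermediate (not isolated)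
7 | (R)-4-benzyl-3-[(2R,3R)-4-chloro-3-hydroxy-2-(propan-2-yl)butanoyl]oxazolidin-2-one | O=C1OC[C@@H](Cc2ccccc2)N1C(=O)[C@@H]([C@@H](O)CCl)C(C)C | intermediate
8 | (R)-4-benzyl-3-[(2R,3R)-4-chloro-2-(propan-2-yl)-3-(triethylsilyloxy)butanoyl]oxazolidin-2-one | O=C1OC[C@@H](Cc2ccccc2)N1C(=O)[C@@H]([C@@H](O[Si](CC)(CC)CC)CCl)C(C)C | intermediate
9 | (2S,3R)-4-chloro-2-(propan-2-yl)-3-(triethylsilyloxy)butan-1-ol | OC[C@@H]([C@@H](O[Si](CC)(CC)CC)CCl)C(C)C | intermediate
10 | 5-{[(2R,3R)-4-chloro-2-(propan-2-yl)-3-(triethylsilyloxy)butyl]sulfanyl}-1-phenyl-1H-tetrazole | c1ccccc1-n1nnnc1SC[C@@H]([C@@H](O[Si](CC)(CC)CC)CCl)C(C)C | intermediate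
11 | 5-{[(2R,3R)-4-chloro-2-(propan-2-yl)-3-(triethylsilyloxy)butyl]sulfonyl}-1-phenyl-1H-tetrazole | O=S(=O)(C[C@@H]([C@@H](O[Si](CC)(CC)CC)CCl)C(C)C)c1nnnn1-c1ccccc1 | intermediate
12 | (R)-linalool, (3R)-3,7-dimethylocta-1,6-dien-3-ol | CC(C)=CCC[C@@](C)(O)C=C | starting material
13 | tert-butyl{[(3R)-3,7-dimethylocta-1,6-dien-3-yl]oxy}dimethylsilane | CC(C)=CCC[C@@](C)(O[Si](C)(C)C(C)(C)C)C=C | intermediate
14 | ozonide (1,2,4-trioxolane) of the trisubstituted alkene of 13 | CC1(C)OOC(CC[C@@](C)(O[Si](C)(C)C(C)(C)C)C=C)O1 | intermediate (not isolated)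
15 | (4R)-4-(tert-butyldimethylsilyloxy)-4-methylhex-5-enal | O=CCC[C@@](C)(O[Si](C)(C)C(C)(C)C)C=C | intermediate
16 | tert-butyl{[(3R)-7,7-dibromo-3-methylhepta-1,6-dien-3-yl]oxy}dimethylsilane | BrC(Br)=CCC[C@@](C)(O[Si](C)(C)C(C)(C)C)C=C | intermediate
17 | [(5R)-5-(tert-butyldimethylsilyloxy)-5-methylhept-6-en-1-yn-1-yl]lithium | [Li]C#CCC[C@@](C)(O[Si](C)(C)C(C)(C)C)C=C | intermediate (not isolated)
18 | tert-butyldimethyl{[(3R)-3-methyloct-1-en-6-yn-3-yl]oxy}silane | CC#CCC[C@@](C)(O[Si](C)(C)C(C)(C)C)C=C | intermediate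
19 | (3R)-3-(tert-butyldimethylsilyloxy)-3-methyloct-6-yne-1,2-diol (both C2 epimers) | CC#CCC[C@@](C)(O[Si](C)(C)C(C)(C)C)C(O)CO | intermediate (not isolated)
20 | (2R)-2-(tert-butyldimethylsilyloxy)-2-methylhept-5-ynal | CC#CCC[C@@](C)(O[Si](C)(C)C(C)(C)C)C=O | intermediate
21 | potassium α-sulfonyl carbanion of 11 | [K+].O=S(=O)([CH-][C@@H]([C@@H](O[Si](CC)(CC)CC)CCl)C(C)C)c1nnnn1-c1ccccc1 | intermediate (not isolated)
22 | {[(2R,3S,4E,6R)-1-chloro-6-methyl-3-(propan-2-yl)-2-(triethylsilyloxy)undec-4-en-9-yn-6-yl]oxy}(tert-butyl)dimethylsilane | CC#CCC[C@@](C)(O[Si](C)(C)C(C)(C)C)/C=C/[C@@H]([C@@H](O[Si](CC)(CC)CC)CCl)C(C)C | intermediate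
23 | (2R,3S,4E,6R)-6-(tert-butyldimethylsilyloxy)-1-chloro-6-methyl-3-(propan-2-yl)undec-4-en-9-yn-2-ol (formed as its tetrabutylammonium alkoxide) | CC#CCC[C@@](C)(O[Si](C)(C)C(C)(C)C)/C=C/[C@@H]([C@@H](O)CCl)C(C)C | intermediate (not isolated)
24 | (2R)-2-[(3S,4E,6R)-6-(tert-butyldimethylsilyloxy)-2,6-dimethylundec-4-en-9-yn-3-yl]oxirane | CC#CCC[C@@](C)(O[Si](C)(C)C(C)(C)C)/C=C/[C@@H]([C@@H]1CO1)C(C)C | intermediate
25 | O-diethylboryl derivative (diethylborinate) of 26 | CCB(CC)O[C@H]1C/C(C)=C/CC[C@@](C)(O[Si](C)(C)C(C)(C)C)/C=C/[C@@H]1C(C)C | intermediate (not isolated)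
26 | (1S,2S,3E,5R,8E)-5-(tert-butyldimethylsilyloxy)-5,9-dimethyl-2-(propan-2-yl)cyclodeca-3,8-dien-1-ol | O[C@H]1C/C(C)=C/CC[C@@](C)(O[Si](C)(C)C(C)(C)C)/C=C/[C@@H]1C(C)C | intermediate
27 | vanillic acid, 4-hydroxy-3-methoxybenzoic acid | COc1cc(C(=O)O)ccc1O | starting material
28 | tert-butyldimethylsilyl 4-(tert-butyldimethylsilyloxy)-3-methoxybenzoate | COc1cc(C(=O)O[Si](C)(C)C(C)(C)C)ccc1O[Si](C)(C)C(C)(C)C | intermediate (not isolated)
29 | 4-(tert-butyldimethylsilyloxy)-3-methoxybenzoic acid | COc1cc(C(=O)O)ccc1O[Si](C)(C)C(C)(C)C | intermediate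
30 | 4-(tert-butyldimethylsilyloxy)-3-methoxybenzoic 2,4,6-trichlorobenzoic anhydride | COc1cc(C(=O)OC(=O)c2c(Cl)cc(Cl)cc2Cl)ccc1O[Si](C)(C)C(C)(C)C | intermediate (not isolated)
31 | (1S,2S,3E,5R,8E)-5-(tert-butyldimethylsilyloxy)-5,9-dimethyl-2-(propan-2-yl)cyclodeca-3,8-dien-1-yl 4-(tert-butyldimethylsilyloxy)-3-methoxybenzoate | COc1cc(C(=O)O[C@H]2C/C(C)=C/CC[C@@](C)(O[Si](C)(C)C(C)(C)C)/C=C/[C@@H]2C(C)C)ccc1O[Si](C)(C)C(C)(C)C | intermediate
32 | (1S,2S,3E,5R,8E)-5-hydroxy-5,9-dimethyl-2-(propan-2-yl)cyclodeca-3,8-dien-1-yl 4-hydroxy-3-methoxybenzoate | COc1cc(C(=O)O[C@H]2C/C(C)=C/CC[C@@](C)(O)/C=C/[C@@H]2C(C)C)ccc1O | target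

**Step count**

Total: 17 steps. Longest linear sequence: 11 steps (steps 1–6, 12, 13, 14, 16, 17); the linalool branch (steps 7–11) and the acid (step 15) run in parallel.

**Steps most likely to fail, with fallbacks**

Step 14 (the proposed new method). Intermolecular coupling may outrun the slow ten-membered closure and give oligomers, the alkyne may insert in the opposite sense, or the epoxide may simply be opened reductively without C–C bond formation. The fallback uses known chemistry only: the C9–C10 bond is made intermolecularly and the ring is closed instead at the sp2–sp3 bond C7–C8 by B-alkyl Suzuki–Miyaura macrocyclization. It sets out from sulfone 11 and comes back to the route at 26. Commercial racemic 2-methyl-2-vinyloxirane is converted by dynamic kinetic asymmetric allylic substitution with hydrogen carbonate (Pd2(dba)3·CHCl3, the appropriate enantiomer of N,N′-(cyclohexane-1,2-diyl)bis[2-(diphenylphosphino)benzamide], Et3B (cat.), NaHCO3, CH2Cl2/H2O; zerovalent palladium π-allyl chemistry) into (2R)-2-methylbut-3-ene-1,2-diol F1. Silylation of both hydroxyls (TBSOTf, 2,6-lutidine) gives the bis-silyl ether F2, selective cleavage of the primary silyl ether (HF·pyridine, pyridine, THF, 0 °C) gives the alcohol F3, and Dess–Martin oxidation gives (2R)-2-(tert-butyldimethylsilyloxy)-2-methylbut-3-enal F4. Julia–Kocienski olefination of 11 (through carbanion 21) with F4 should give the E-diene chloride F5, and TBAF closes it to the epoxide F6 as in step 13. Opening of the epoxide at its CH2 carbon with LiC≡CH·H2NCH2CH2NH2 in DMSO gives the homopropargylic alcohol F7. Zirconium-catalysed methylalumination with iodinolysis (Me3Al, Cp2ZrCl2, CH2Cl2, 0 °C; then I2, THF), a Negishi carboalumination, gives the (E)-vinyl iodide F8 with the methyl already on C9. Hydroboration of the monosubstituted vinyl group with 9-BBN gives the B-alkyl-9-borabicyclo[3.3.1]nonane F9 (not isolated; the free hydroxyl is borinated in the flask and freed on work-up). Intramolecular Suzuki–Miyaura coupling (Pd(dppf)Cl2, AsPh3, Cs2CO3, DMF/THF/H2O, high dilution) then joins C7 to C8 with retention of the alkene geometry and gives 26.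

Step 12. Addition of the metalated tetrazolyl sulfone to the neopentyl-type α-silyloxy aldehyde may be slow, letting the carbanion decompose, and the kinetically controlled E-selectivity may erode. The fallback is the two-stage Julia–Lythgoe olefination, in which the geometry is set in a separate reductive elimination; it sets out from alcohol 9 (with aldehyde 20) and comes back at 22. Alcohol 9 is converted with PhSSPh and PBu3 into the phenyl sulfide F10 and oxidized with mCPBA to the phenyl sulfone F11. Its α-lithio derivative F12 (n-BuLi, THF, −78 °C; not isolated) is added to 20 and the alkoxide is acetylated in the flask (Ac2O) to give the β-acetoxy sulfone F13 as a diastereomer mixture. Reductive elimination with SmI2 (THF/HMPA, −78 °C), which goes through an equilibrating alkenyl radical or organosamarium species and leaves the alkyl chloride and the alkyne alone at this temperature, should give the E-alkene 22.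

Step 17. Cleavage of the hindered tertiary silyl ether may stall, and forcing the fluoride conditions may bring ester cleavage or elimination of the vanillate. The fallback removes the tertiary silyl group before the ester exists and relies on chemoselective acylation; it sets out from 26 and comes back at the target 32. Compound 26 is desilylated under forcing conditions (TBAF, THF, 60 °C) to the diol F14. Only the secondary C1 hydroxyl is then acylated with the mixed anhydride 30 (from 29 as in step 16; DMAP, toluene), the tertiary alcohol being inert, to give the mono-ester F15. Mild removal of the aryl silyl ether (TBAF, AcOH, THF, 0 °C) gives 32.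

**Further compounds**

F1 | step 14 | (2R)-2-methylbut-3-ene-1,2-diol | C=C[C@@](C)(O)CO
F2 | step 14 | (2R)-1,2-bis(tert-butyldimethylsilyloxy)-2-methylbut-3-ene | C=C[C@@](C)(O[Si](C)(C)C(C)(C)C)CO[Si](C)(C)C(C)(C)C
F3 | step 14 | (2R)-2-(tert-butyldimethylsilyloxy)-2-methylbut-3-en-1-ol | C=C[C@@](C)(O[Si](C)(C)C(C)(C)C)CO
F4 | step 14 | (2R)-2-(tert-butyldimethylsilyloxy)-2-methylbut-3-enal | C=C[C@@](C)(O[Si](C)(C)C(C)(C)C)C=O
F5 | step 14 | tert-butyl{[(3R,4E,6S,7R)-8-chloro-3-methyl-6-(propan-2-yl)-7-(triethylsilyloxy)octa-1,4-dien-3-yl]oxy}dimethylsilane | C=C[C@@](C)(O[Si](C)(C)C(C)(C)C)/C=C/[C@@H]([C@@H](O[Si](CC)(CC)CC)CCl)C(C)C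
F6 | step 14 | (2R)-2-[(3S,4E,6R)-6-(tert-butyldimethylsilyloxy)-2,6-dimethylocta-4,7-dien-3-yl]oxirane | C=C[C@@](C)(O[Si](C)(C)C(C)(C)C)/C=C/[C@@H]([C@@H]1CO1)C(C)C
F7 | step 14 | (4S,5S,6E,8R)-8-(tert-butyldimethylsilyloxy)-8-methyl-5-(propan-2-yl)deca-6,9-dien-1-yn-4-ol | C=C[C@@](C)(O[Si](C)(C)C(C)(C)C)/C=C/[C@@H]([C@@H](O)CC#C)C(C)C
F8 | step 14 | (1E,4S,5S,6E,8R)-8-(tert-butyldimethylsilyloxy)-1-iodo-2,8-dimethyl-5-(propan-2-yl)deca-1,6,9-trien-4-ol | C=C[C@@](C)(O[Si](C)(C)C(C)(C)C)/C=C/[C@@H]([C@@H](O)C/C(C)=C/I)C(C)C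
F9 | step 14 | B-alkyl-9-borabicyclo[3.3.1]nonane from F8 (hydroxyl borinated as well; not isolated) | C1CCC2CCCC1B2CC[C@@](C)(O[Si](C)(C)C(C)(C)C)/C=C/[C@@H]([C@@H](OB1C2CCCC1CCC2)C/C(C)=C/I)C(C)C
F10 | step 12 | {[(2R,3R)-4-chloro-2-(propan-2-yl)-3-(triethylsilyloxy)butyl]sulfanyl}benzene | c1ccccc1SC[C@@H]([C@@H](O[Si](CC)(CC)CC)CCl)C(C)C
F11 | step 12 | {[(2R,3R)-4-chloro-2-(propan-2-yl)-3-(triethylsilyloxy)butyl]sulfonyl}benzene | O=S(=O)(C[C@@H]([C@@H](O[Si](CC)(CC)CC)CCl)C(C)C)c1ccccc1
F12 | step 12 | α-lithio derivative of F11 (not isolated) | [Li]C(S(=O)(=O)c1ccccc1)[C@@H]([C@@H](O[Si](CC)(CC)CC)CCl)C(C)C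
F13 | step 12 | β-acetoxy phenyl sulfone from F12 and 20 (diastereomer mixture at the two new centres) | CC#CCC[C@@](C)(O[Si](C)(C)C(C)(C)C)C(OC(C)=O)C(S(=O)(=O)c1ccccc1)[C@@H]([C@@H](O[Si](CC)(CC)CC)CCl)C(C)C
F14 | step 17 | (1S,2S,3E,5R,8E)-5,9-dimethyl-2-(propan-2-yl)cyclodeca-3,8-diene-1,5-diol | O[C@H]1C/C(C)=C/CC[C@@](C)(O)/C=C/[C@@H]1C(C)C
F15 | step 17 | (1S,2S,3E,5R,8E)-5-hydroxy-5,9-dimethyl-2-(propan-2-yl)cyclodeca-3,8-dien-1-yl 4-(tert-butyldimethylsilyloxy)-3-methoxybenzoate | COc1cc(C(=O)O[C@H]2C/C(C)=C/CC[C@@](C)(O)/C=C/[C@@H]2C(C)C)ccc1O[Si](C)(C)C(C)(C)C
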